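**Plan**

- Retrosynthesis: ring B is cut at C7–C8 (Friedel–Crafts acylation) and C5–C6 (acetate aldol, then dehydration). The lactone is cut at O–C19 and C10–C20 in one operation (formaldehyde aldol–lactonisation). C9–C10 (Pd α-arylation) and C4–CH3 (auxiliary-controlled methylation) are cut last.
- Forward: ring C bromide 9 (six steps from 1,3-dimethoxybenzene) and ring A keto ester 15 (two steps) are joined at C9–C10. The lactone ring closes next, ring B last, followed by reduction and deprotection.
- Enabling feature: in ring A the C5 ketone lies between quaternary C4 (CH3, C19 ester) and C10 (aryl, H). C10 is therefore the only enolisable α-carbon, and a C20 hydroxymethyl can reach C19 only when cis (1,3-diaxial) to it.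
- Stereochemistry: C4 comes from methylation of the D-valine tert-butyl ester enamine. C10 is relayed from C4 by lactonisation-driven aldol equilibration. C5 comes from axial protonation in the Li/NH3 reduction of the C5=C6 enone (trans A/B).
- Oxygen pattern: O11 is benzyl (lost in the Li/NH3 step), O14 is methyl (removed last by BCl3 chelated to the C7 ketone), O12 methyl is kept.

Key step: step 10

Assumption: the toluene/HMPA variant of the D-valine tert-butyl ester enamine methylation is taken to give the (S)-keto ester; the sense of this auxiliary inverts with the coordinating additive, so the THF variant (or the L-valine ester) would be used if it proved opposite.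

Positions are given in abietane numbering (C1–C20). Ar = 2-(benzyloxy)-3,5-dimethoxy-4-(propan-2-yl)phenyl, attached through the future C9.

**Route**

Step 1
Reactants: 1 1,3-dimethoxybenzene
Product: 3 2-(2,6-dimethoxyphenyl)propan-2-ol, via aryllithium 2 (not isolated)
Conditions: n-BuLi, THF, 0 °C → rt; acetone, −78 °C → rt; H2O
Reagents that add atoms: acetone, CC(C)=O
Why: Directed ortho-metalation: the two methoxy groups jointly direct n-BuLi to C2, and the aryllithium adds to acetone (1,2-addition) to bring in the three carbons of the future C13 isopropyl group.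

Step 2
Reactants: 3 2-(2,6-dimethoxyphenyl)propan-2-ol
Product: 4 1,3-dimethoxy-2-(propan-2-yl)benzene
Conditions: Et3SiH, CF3CO2H, CH2Cl2, 0 °C → rt
Reagents that add atoms: none
Why: Ionic hydrogenation: CF3CO2H ionises the tertiary benzylic alcohol to a cumyl cation stabilised by both ortho methoxy groups, and Et3SiH delivers hydride.

Step 3
Reactants: 4 1,3-dimethoxy-2-(propan-2-yl)benzene
Product: 5 2,4-dimethoxy-3-(propan-2-yl)benzaldehyde
Conditions: Cl2CHOMe, TiCl4, CH2Cl2, −10 → 0 °C; H2O
Reagents that add atoms: dichloromethyl methyl ether, COC(Cl)Cl; water, O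
Why: Rieche formylation (Friedel–Crafts type): C4 and C6 are equivalent by symmetry and each is ortho to one methoxy group and para to the other, so a single aldehyde should form.

Step 4
Reactants: 5 2,4-dimethoxy-3-(propan-2-yl)benzaldehyde
Product: 7 2,4-dimethoxy-3-(propan-2-yl)phenol, via aryl formate 6 (not isolated)
Conditions: mCPBA, CH2Cl2, rt; then K2CO3 (cat.), MeOH, rt
Reagents that add atoms: 3-chloroperoxybenzoic acid, OOC(=O)c1cccc(Cl)c1
Why: Dakin-type Baeyer–Villiger oxidation: the electron-rich aryl group migrates to oxygen in the Criegee intermediate to give formate 6, and methanolysis frees the phenol oxygen that becomes O11.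

Step 5
Reactants: 7 2,4-dimethoxy-3-(propan-2-yl)phenol
Product: 8 6-bromo-2,4-dimethoxy-3-(propan-2-yl)phenol
Conditions: NBS (1.0 equiv), i-Pr2NH (cat.), CH2Cl2, 0 °C
Reagents that add atoms: N-bromosuccinimide, BrN1C(=O)CCC1=O
Why: Amine-catalysed ortho-bromination of a phenol: the para position is occupied by OMe, so the hydrogen-bonded phenol, the strongest activating group, should direct bromine to its single free ortho carbon, the future C9.

Step 6
Reactants: 8 6-bromo-2,4-dimethoxy-3-(propan-2-yl)phenol
Product: 9 2-(benzyloxy)-1-bromo-3,5-dimethoxy-4-(propan-2-yl)benzene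
Conditions: BnBr, K2CO3, DMF, 50 °C
Reagents that add atoms: benzyl bromide, BrCc1ccccc1
Why: Williamson ether synthesis: the phenoxide is benzylated so that O11 is carried as an ether that survives the basic and acidic steps and is removed reductively in step 14.

Step 7
Reactants: 10 methyl 2-oxocyclohexane-1-carboxylate; 11 tert-butyl D-valinate (free base from the commercial hydrochloride)
Product: 12 methyl 2-{[(2R)-1-tert-butoxy-3-methyl-1-oxobutan-2-yl]amino}cyclohex-1-ene-1-carboxylate
Conditions: TsOH (cat.), toluene, reflux, Dean–Stark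
Reagents that add atoms: none
Why: Acid-catalysed condensation with azeotropic removal of water gives the conjugated, hydrogen-bonded enamino ester (vinylogous carbamate) that carries the valine auxiliary.

Step 8
Reactants: 12 methyl 2-{[(2R)-1-tert-butoxy-3-methyl-1-oxobutan-2-yl]amino}cyclohex-1-ene-1-carboxylate
Product: 15 methyl (1S)-1-methyl-2-oxocyclohexane-1-carboxylate, via lithio-enamine 13 (not isolated), via methylated imine 14 (not isolated)
Conditions: LiN(i-Pr)2, toluene, −78 °C; HMPA (1 equiv); MeI, −78 → −55 °C; then aq. citric acid, rt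
Reagents that add atoms: iodomethane, CI; water, O
Why: Auxiliary-controlled alkylation of a chelated lithio-enamine (aza-enolate): lithium is held between the nitrogen and the valine ester carbonyl, HMPA bound to lithium opposite the isopropyl group is taken to block one face, iodomethane enters from the other to create quaternary C4 as (S), and mild aqueous acid hydrolyses the imine and releases the auxiliary.

Step 9
Reactants: 15 methyl (1S)-1-methyl-2-oxocyclohexane-1-carboxylate; 9 2-(benzyloxy)-1-bromo-3,5-dimethoxy-4-(propan-2-yl)benzene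
Product: 16 methyl (1S)-3-Ar-1-methyl-2-oxocyclohexane-1-carboxylate (both C3 epimers)
Conditions: Pd2(dba)3 (cat.), XPhos, K3PO4, toluene, 90 °C
Reagents that add atoms: none
Why: Palladium-catalysed ketone α-arylation: the ketone can enolise only toward C3 because C1 is quaternary, the zerovalent palladium–XPhos complex inserts into the hindered electron-rich C–Br bond, and the phosphate base spares the non-enolisable β-keto ester from retro-Claisen cleavage; the C3 configuration is erased in step 10.

Step 10
Reactants: 16 methyl (1S)-3-Ar-1-methyl-2-oxocyclohexane-1-carboxylate (both C3 epimers); 17 formaldehyde (introduced as paraformaldehyde)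
Product: 19 (1S,5R)-5-Ar-1-methyl-3-oxabicyclo[3.3.1]nonane-2,9-dione, via hydroxymethyl ketone 18 (not isolated)
Conditions: (CH2O)n (5 equiv), DBU (1 equiv), THF, 50 °C
Reagents that add atoms: none
Why: DBU removes the C3 hydrogen of 16 (abietane C10), the only α-hydrogen of the ketone and a benzylic one, so both epimers converge on one enolate, which adds to formaldehyde (crossed aldol) and forms C10–C20 as a mixture of hydroxymethyl ketones. The closest known reaction type is base-mediated hydroxymethylation of an α-aryl ketone with formaldehyde followed by lactonisation of a δ-hydroxy ester. Only in 18, where hydroxymethyl and methyl ester are cis and can both be axial on the ring A chair, can the oxygen reach C19; it closes the six-membered lactone by 6-exo-trig acyl substitution with loss of methanol, which creates the 3-oxabicyclo[3.3.1]nonane. The new stereocentre C10 is thus controlled by the existing C4 centre through the ring closure: the trans epimer cannot lactonise and should return to the enolate by retro-aldol cleavage, made easy by the aryl-stabilised enolate. Regioselective enolisation is secured by quaternary C4, and an amidine is used in place of an alkoxide because the non-enolisable β-keto ester is open to retro-Claisen ring cleavage. Once the lactone is closed, C4–C5 cleavage would need a bridgehead enolate, so 19 should persist under the conditions.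

Step 11
Reactants: 19 (1S,5R)-5-Ar-1-methyl-3-oxabicyclo[3.3.1]nonane-2,9-dione; 20 tert-butyl acetate
Product: 22 tert-butyl 2-[(1S,5R,9S)-5-Ar-9-hydroxy-1-methyl-2-oxo-3-oxabicyclo[3.3.1]nonan-9-yl]acetate, via lithium ester enolate 21 (not isolated)
Conditions: LiN(i-Pr)2, THF, −78 °C; then 19, −78 °C; AcOH, −78 °C
Reagents that add atoms: none
Why: Aldol addition of a lithium ester enolate to the bridging ketone, which has no α-hydrogen and is more electrophilic than the neopentyl lactone carbonyl; attack is expected from the less hindered lactone-bridge face, and the carbinol configuration is of no consequence because this carbon becomes sp2 in step 12.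

Step 12
Reactants: 22 tert-butyl 2-[(1S,5R,9S)-5-Ar-9-hydroxy-1-methyl-2-oxo-3-oxabicyclo[3.3.1]nonan-9-yl]acetate
Product: 23 tert-butyl (2E)-2-[(1S,5R)-5-Ar-1-methyl-2-oxo-3-oxabicyclo[3.3.1]nonan-9-ylidene]acetate
Conditions: SOCl2, pyridine, 0 °C → rt
Reagents that add atoms: none
Why: Dehydration of a tertiary β-hydroxy ester through its chlorosulfite (pyridine-mediated elimination): only the C6 hydrogens are available because C4 and C10 are quaternary, so one regioisomer forms, and the E isomer with the ester on the C10 side is expected to prevail because the other geometry presses the ester against the eclipsed C4 methyl group.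

Step 13
Reactants: 23 tert-butyl (2E)-2-[(1S,5R)-5-Ar-1-methyl-2-oxo-3-oxabicyclo[3.3.1]nonan-9-ylidene]acetate
Product: 26 (4S,10R)-11-(benzyloxy)-12,14-dimethoxy-7-oxoabieta-5,8,11,13-tetraen-19,20-olide, via unsaturated acid 24 (not isolated), via acid chloride 25 (not isolated)
Conditions: CF3CO2H, CH2Cl2, 0 °C → rt, evaporate; (COCl)2, DMF (cat.), CH2Cl2, 0 °C; SnCl4, −78 → 0 °C
Reagents that add atoms: none
Why: Acidolysis of the tert-butyl ester, conversion into the acid chloride and SnCl4-promoted intramolecular Friedel–Crafts acylation: C8 is the only unsubstituted ring C carbon, is activated ortho and para by the two methoxy groups and lies next to the acyl carbon in the E isomer, so the six-membered ring B should close to a 4,4-disubstituted naphthalen-1(4H)-one at temperatures the benzyl ether tolerates.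

Step 14
Reactants: 26 (4S,10R)-11-(benzyloxy)-12,14-dimethoxy-7-oxoabieta-5,8,11,13-tetraen-19,20-olide
Product: 27 (4S,5R,10R)-11-hydroxy-12,14-dimethoxy-7-oxoabieta-8,11,13-trien-19,20-olide
Conditions: Li (6 equiv), NH3(l)/THF, t-BuOH (1 equiv), −78 °C; isoprene; NH4Cl
Reagents that add atoms: none
Why: Dissolving-metal (Birch-type) enone reduction: the β-carbanion at C5 is protonated axially on the face opposite the lactone bridge to give the more stable trans A/B fusion (5R), the C7 carbonyl stays masked as its lithium enolate until the quench, and the same medium cleaves the benzyl aryl ether reductively.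

Step 15
Reactants: 27 (4S,5R,10R)-11-hydroxy-12,14-dimethoxy-7-oxoabieta-8,11,13-trien-19,20-olide
Product: 28 (4S,5R,10R)-11,14-dihydroxy-12-methoxy-7-oxoabieta-8,11,13-trien-19,20-olide (CNP0159814.2)
Conditions: BCl3 (3 equiv), CH2Cl2, −78 → 0 °C; aq. NaHCO3
Reagents that add atoms: none
Why: Chelation-controlled Lewis acid ether cleavage: BCl3 held between the C7 carbonyl and the peri O14 removes that methyl group as chloromethane, while the non-chelated O12 methyl ether and the lactone should stay intact.

**Compound list**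

1 | 1,3-dimethoxybenzene | COc1cccc(OC)c1 | starting material
2 | (2,6-dimethoxyphenyl)lithium | [Li]c1c(OC)cccc1OC | intermediate (not isolated)
3 | 2-(2,6-dimethoxyphenyl)propan-2-ol | COc1cccc(OC)c1C(C)(C)O | intermediate
4 | 1,3-dimethoxy-2-(propan-2-yl)benzene | COc1cccc(OC)c1C(C)C | intermediate
5 | 2,4-dimethoxy-3-(propan-2-yl)benzaldehyde | COc1ccc(C=O)c(OC)c1C(C)C | intermediate
6 | 2,4-dimethoxy-3-(propan-2-yl)phenyl formate | COc1ccc(OC=O)c(OC)c1C(C)C | intermediate (not isolated)
7 | 2,4-dimethoxy-3-(propan-2-yl)phenol | COc1ccc(O)c(OC)c1C(C)C | intermediate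
8 | 6-bromo-2,4-dimethoxy-3-(propan-2-yl)phenol | COc1cc(Br)c(O)c(OC)c1C(C)C | intermediate
9 | 2-(benzyloxy)-1-bromo-3,5-dimethoxy-4-(propan-2-yl)benzene | COc1cc(Br)c(OCc2ccccc2)c(OC)c1C(C)C | intermediate
10 | methyl 2-oxocyclohexane-1-carboxylate | COC(=O)C1CCCCC1=O | starting material
11 | tert-butyl D-valinate | CC(C)[C@@H](N)C(=O)OC(C)(C)C | starting material
12 | methyl 2-{[(2R)-1-tert-butoxy-3-methyl-1-oxobutan-2-yl]amino}cyclohex-1-ene-1-carboxylate | COC(=O)C1=C(N[C@H](C(C)C)C(=O)OC(C)(C)C)CCCC1 | intermediate
13 | N-lithio derivative of 12 (lithium aza-enolate) | COC(=O)C1=C(N([Li])[C@H](C(C)C)C(=O)OC(C)(C)C)CCCC1 | intermediate (not isolated)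
14 | methyl (1S)-2-{[(2R)-1-tert-butoxy-3-methyl-1-oxobutan-2-yl]imino}-1-methylcyclohexane-1-carboxylate | COC(=O)[C@@]1(C)CCCCC1=N[C@H](C(C)C)C(=O)OC(C)(C)C | intermediate (not isolated)
15 | methyl (1S)-1-methyl-2-oxocyclohexane-1-carboxylate | COC(=O)[C@@]1(C)CCCCC1=O | intermediate
16 | methyl (1S)-3-[2-(benzyloxy)-3,5-dimethoxy-4-(propan-2-yl)phenyl]-1-methyl-2-oxocyclohexane-1-carboxylate, both C3 epimers | COc1cc(C2CCC[C@](C)(C(=O)OC)C2=O)c(OCc2ccccc2)c(OC)c1C(C)C | intermediate
17 | formaldehyde (introduced as paraformaldehyde) | C=O | starting material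
18 | methyl (1S,3R)-3-Ar-3-(hydroxymethyl)-1-methyl-2-oxocyclohexane-1-carboxylate (hydroxymethyl cis to the ester) | COc1cc([C@@]2(CO)CCC[C@](C)(C(=O)OC)C2=O)c(OCc2ccccc2)c(OC)c1C(C)C | intermediate (not isolated)
19 | (1S,5R)-5-[2-(benzyloxy)-3,5-dimethoxy-4-(propan-2-yl)phenyl]-1-methyl-3-oxabicyclo[3.3.1]nonane-2,9-dione | COc1cc([C@]23CCC[C@](C)(C(=O)OC2)C3=O)c(OCc2ccccc2)c(OC)c1C(C)C | intermediate
20 | tert-butyl acetate | CC(=O)OC(C)(C)C | starting material
21 | lithium 1-tert-butoxyethen-1-olate (lithium enolate of 20) | [Li]OC(=C)OC(C)(C)C | intermediate (not isolated)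
22 | tert-butyl 2-[(1S,5R,9S)-5-Ar-9-hydroxy-1-methyl-2-oxo-3-oxabicyclo[3.3.1]nonan-9-yl]acetate (CH2CO2t-Bu on the lactone-bridge face) | COc1cc([C@]23CCC[C@](C)(C(=O)OC2)[C@]3(O)CC(=O)OC(C)(C)C)c(OCc2ccccc2)c(OC)c1C(C)C | intermediate
23 | tert-butyl (2E)-2-[(1S,5R)-5-Ar-1-methyl-2-oxo-3-oxabicyclo[3.3.1]nonan-9-ylidene]acetate (ester on the aryl-bearing side) | COc1cc([C@]23CCC[C@](C)(C(=O)OC2)/C3=C/C(=O)OC(C)(C)C)c(OCc2ccccc2)c(OC)c1C(C)C | intermediate
24 | (2E)-2-[(1S,5R)-5-Ar-1-methyl-2-oxo-3-oxabicyclo[3.3.1]nonan-9-ylidene]acetic acid | COc1cc([C@]23CCC[C@](C)(C(=O)OC2)/C3=C/C(O)=O)c(OCc2ccccc2)c(OC)c1C(C)C | intermediate (not isolated)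
25 | (2E)-2-[(1S,5R)-5-Ar-1-methyl-2-oxo-3-oxabicyclo[3.3.1]nonan-9-ylidene]acetyl chloride | COc1cc([C@]23CCC[C@](C)(C(=O)OC2)/C3=C/C(Cl)=O)c(OCc2ccccc2)c(OC)c1C(C)C | intermediate (not isolated)
26 | (4S,10R)-11-(benzyloxy)-12,14-dimethoxy-7-oxoabieta-5,8,11,13-tetraen-19,20-olide (lactone C19(=O)–O–C20) | COc1c(OCc4ccccc4)c2c(c(OC)c1C(C)C)C(=O)C=C1[C@]23CCC[C@]1(C)C(=O)OC3 | intermediate
27 | (4S,5R,10R)-11-hydroxy-12,14-dimethoxy-7-oxoabieta-8,11,13-trien-19,20-olide | COc1c(O)c2c(c(OC)c1C(C)C)C(=O)C[C@@H]1[C@]23CCC[C@]1(C)C(=O)OC3 | intermediate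
28 | (4S,5R,10R)-11,14-dihydroxy-12-methoxy-7-oxoabieta-8,11,13-trien-19,20-olide (CNP0159814.2) | COc1c(O)c2c(c(O)c1C(C)C)C(=O)C[C@@H]1[C@]23CCC[C@]1(C)C(=O)OC3 | target

**Count**

Total steps: 15. Longest linear sequence: 13 steps (steps 1–6, then 9–15).

**Steps most likely to fail**

Step 10. Enolisation by the amidine may be too slow, or retro-aldol cleavage may outrun lactonisation so that the cis hydroxymethyl ketone never builds up; methanol released in the step may also open ring A by retro-Claisen cleavage. The fallback sets out from 16 and returns at 19. KN(SiMe3)2 and Me3SiCl convert 16 into the trimethylsilyl enol ether F1. Sc(OTf)3-catalysed Mukaiyama hydroxymethylation with aqueous formaldehyde in THF then forms C10–C20 without base and gives hydroxymethyl ketone 18 beside the (1S,3S)-hydroxymethyl ketone F2. TsOH in toluene lactonises 18 to 19. F2 cannot cyclise; it is separated and returned to 16 by brief DBU treatment (retro-aldol) for another pass.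

Step 11. The aldol addition at a ketone flanked by two quaternary carbons may revert on warming, or the enolate may be acylated at the lactone carbonyl. The fallback sets out from 19 and returns at 24. LiC≡COEt (from ethoxyacetylene and n-BuLi, THF, −78 °C), a slim nucleophile that adds irreversibly, gives the propargylic alcohol F3. Meyer–Schuster rearrangement (Sc(OTf)3 cat., EtOH/CH2Cl2) gives the ethyl ylidene acetate F4. LiOH in THF/H2O followed by acidification, which re-closes the lactone should it open, gives acid 24, which continues in step 13 from the oxalyl chloride stage.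

Step 13. The acyl group may sit on the C4 side of the exocyclic double bond and fail to isomerise under the Lewis acid, so that it cannot reach C8; the acid may also cause loss or migration of the benzyl group. The fallback sets out from 23 (either geometry) and returns at 26. Mg in MeOH reduces the conjugated double bond to the saturated tert-butyl ester F5. CF3CO2H, then (COCl)2 and SnCl4 as in step 13, lead through the saturated acid F6 and the saturated acid chloride F7 to the saturated tricyclic ketone F8, whose ring closure no longer depends on alkene geometry. LiN(SiMe3)2 and Me3SiCl give the trimethylsilyl enol ether F9, and Saegusa–Ito oxidation with Pd(OAc)2 in MeCN restores the C5=C6 double bond to give 26.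

**Further compounds**

F1 | step 10 | methyl (1S)-3-Ar-1-methyl-2-[(trimethylsilyl)oxy]cyclohex-2-ene-1-carboxylate | COc1cc(C2=C(O[Si](C)(C)C)[C@@](C)(C(=O)OC)CCC2)c(OCc2ccccc2)c(OC)c1C(C)C
F2 | step 10 | methyl (1S,3S)-3-Ar-3-(hydroxymethyl)-1-methyl-2-oxocyclohexane-1-carboxylate | COc1cc([C@]2(CO)CCC[C@](C)(C(=O)OC)C2=O)c(OCc2ccccc2)c(OC)c1C(C)C
F3 | step 11 | (1S,5R,9R)-5-Ar-9-(ethoxyethynyl)-9-hydroxy-1-methyl-3-oxabicyclo[3.3.1]nonan-2-one | COc1cc([C@]23CCC[C@](C)(C(=O)OC2)[C@]3(O)C#COCC)c(OCc2ccccc2)c(OC)c1C(C)C
F4 | step 11 | ethyl (2E)-2-[(1S,5R)-5-Ar-1-methyl-2-oxo-3-oxabicyclo[3.3.1]nonan-9-ylidene]acetate | COc1cc([C@]23CCC[C@](C)(C(=O)OC2)/C3=C/C(=O)OCC)c(OCc2ccccc2)c(OC)c1C(C)C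
F5 | step 13 | tert-butyl 2-[(1S,5R)-5-Ar-1-methyl-2-oxo-3-oxabicyclo[3.3.1]nonan-9-yl]acetate, C9 epimers | COc1cc([C@]23CCC[C@](C)(C(=O)OC2)C3CC(=O)OC(C)(C)C)c(OCc2ccccc2)c(OC)c1C(C)C
F6 | step 13 | 2-[(1S,5R)-5-Ar-1-methyl-2-oxo-3-oxabicyclo[3.3.1]nonan-9-yl]acetic acid, C9 epimers | COc1cc([C@]23CCC[C@](C)(C(=O)OC2)C3CC(O)=O)c(OCc2ccccc2)c(OC)c1C(C)C
F7 | step 13 | 2-[(1S,5R)-5-Ar-1-methyl-2-oxo-3-oxabicyclo[3.3.1]nonan-9-yl]acetyl chloride, C9 epimers | COc1cc([C@]23CCC[C@](C)(C(=O)OC2)C3CC(Cl)=O)c(OCc2ccccc2)c(OC)c1C(C)C
F8 | step 13 | (4S,10R)-11-(benzyloxy)-12,14-dimethoxy-7-oxoabieta-8,11,13-trien-19,20-olide, C5 epimers | COc1c(OCc4ccccc4)c2c(c(OC)c1C(C)C)C(=O)CC1[C@]23CCC[C@]1(C)C(=O)OC3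
F9 | step 13 | (4S,10R)-11-(benzyloxy)-12,14-dimethoxy-7-[(trimethylsilyl)oxy]abieta-6,8,11,13-tetraen-19,20-olide, C5 epimers | COc1c(OCc4ccccc4)c2c(c(OC)c1C(C)C)C(O[Si](C)(C)C)=CC1[C@]23CCC[C@]1(C)C(=O)OC3
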